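**Retrosynthetic overview**
- Rings A and B are bought ready-made as acetophenone 1 and aldehyde 2. Ring C is the only ring that is built.
- Disconnection a: the Cα=Cβ bond of the three-carbon bridge, made by Claisen–Schmidt condensation of 1 with 2 (aldol 3, then chalcone 4).
- Disconnection b: the O1–C2 bond of ring C, made by oxa-Michael closure to flavanone 5 and dehydrogenation in the same pot to flavone 6.
- Disconnection c: the 5-OH travels as OMe and is freed last by carbonyl-chelated BCl3 cleavage (chelate 7) to give target 8.

Assumption: the target is a flat, achiral flavone with no stereocentre, so there is no enantiomer to choose, and 1 is taken as a catalogue compound.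

**Step 1**
Reactants: 1 2'-hydroxy-3',4',6'-trimethoxyacetophenone; 2 2,3-dimethoxybenzaldehyde
Product: 4 (E)-2'-hydroxy-2,3,3',4',6'-pentamethoxychalcone, via aldol adduct 3 (not isolated)
Conditions: KOH (10 equiv, 50% aq), EtOH, 0 °C to rt, 24–48 h; then 2 M HCl to pH 3
Reagents that add atoms: none
Why: In this Claisen–Schmidt (crossed aldol) condensation only 1 can enolise and only 2 is a reactive non-enolisable electrophile, and E1cB loss of water from racemic aldol 3 gives the conjugated, thermodynamically favoured E-enone, so no stereocentre remains.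

**Step 2**
Reactants: 4 (E)-2'-hydroxy-2,3,3',4',6'-pentamethoxychalcone
Product: 6 flavone pentamethyl ether (2',3',5,7,8-pentamethoxyflavone), via flavanone 5 (not isolated)
Conditions: I2 (10 mol %), DMSO, 130 °C, 3 h
Reagents that add atoms: none
Why: In this iodine-catalysed oxidative cyclisation of a 2'-hydroxychalcone, the only free phenol closes ring C by 6-endo oxa-Michael addition and fixes the 5,7,8 pattern, the racemic C2 centre of 5 is erased by dehydrogenation to the aromatic pyranone, and DMSO is the terminal oxidant that keeps the small iodine charge turning over so that ring A is not iodinated.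

**Step 3**
Reactants: 6 flavone pentamethyl ether (2',3',5,7,8-pentamethoxyflavone)
Product: 8 target flavone 5-hydroxy-2',3',7,8-tetramethoxyflavone, via dichloroboron chelate 7 (not isolated)
Conditions: BCl3 (1.0 M in CH2Cl2, 1.5 equiv), CH2Cl2, −78 °C to 0 °C, 1–2 h; then H2O
Reagents that add atoms: none
Why: In this chelation-directed Lewis acid O-demethylation, BCl3 binds the C4 carbonyl and only the peri 5-OMe can form a six-membered boron chelate, so chloride removes that methyl much faster than the other four, while the cold aprotic medium avoids Wessely–Moser isomerisation, and no stereocentre is made.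

**Compound list**
1 | 2'-hydroxy-3',4',6'-trimethoxyacetophenone | CC(=O)c1c(O)c(OC)c(OC)cc1OC | starting material
2 | 2,3-dimethoxybenzaldehyde | COc1cccc(C=O)c1OC | starting material
3 | 3-(2,3-dimethoxyphenyl)-3-hydroxy-1-(2-hydroxy-3,4,6-trimethoxyphenyl)propan-1-one (racemic aldol adduct, not isolated) | COc1cccc(C(O)CC(=O)c2c(O)c(OC)c(OC)cc2OC)c1OC | intermediate
4 | (E)-3-(2,3-dimethoxyphenyl)-1-(2-hydroxy-3,4,6-trimethoxyphenyl)prop-2-en-1-one, i.e. (E)-2'-hydroxy-2,3,3',4',6'-pentamethoxychalcone | COc1cccc(/C=C/C(=O)c2c(O)c(OC)c(OC)cc2OC)c1OC | intermediate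
5 | 2',3',5,7,8-pentamethoxyflavanone (racemic, not isolated) | COc1cccc(C2CC(=O)c3c(OC)cc(OC)c(OC)c3O2)c1OC | intermediate
6 | 2',3',5,7,8-pentamethoxyflavone | COc1cccc(-c2cc(=O)c3c(OC)cc(OC)c(OC)c3o2)c1OC | intermediate
7 | 5-(dichloroboryloxy)-2',3',7,8-tetramethoxyflavone (boron chelated to the C4 carbonyl, not isolated) | COc1cccc(-c2cc(=O)c3c(OB(Cl)Cl)cc(OC)c(OC)c3o2)c1OC | intermediate
8 | 5-hydroxy-2',3',7,8-tetramethoxyflavone (achiral) | COc1cccc(-c2cc(=O)c3c(O)cc(OC)c(OC)c3o2)c1OC | target

**Totals**
- Total step count: 3.
- Longest linear sequence: 3.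

**Steps most likely to fail, with fallbacks**

Risk 1, step 3. The crowded 8-OMe and 2'-OMe groups may also be cut by BCl3, which would give mixtures of phenols. The fallback sets out from 6 and comes back at 8, and it replaces selective removal with selective re-installation.
- All five ethers of 6 are cleaved with excess BBr3 (CH2Cl2, −78 °C to rt, no hot protic acid) to give 2',3',5,7,8-pentahydroxyflavone F1.
- F1 is then methylated under argon with MeI (4.2 equiv) and K2CO3 in acetone.
- The hydrogen-bonded 5-OH is the least acidic and least nucleophilic phenol, so it stays free while the other four are methylated, giving 8.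

Risk 2, step 2. Possible problems are iodination of the activated C6–H of ring A, partial ether cleavage at 130 °C, and aurone formation. The fallback sets out from 4 and comes back at 6, and it separates ring closure from oxidation and uses no halogen.
- Chalcone 4 is closed under non-oxidising conditions (NaOAc, EtOH, reflux) to flavanone 5, which is now isolated.
- Flavanone 5 is dehydrogenated by hydride abstraction from the benzylic, oxygen-bearing C2 with DDQ (dioxane, reflux) to give 6.
- New compounds on this way: none F0.

Risk 3, step 1. The hindered, electron-rich phenoxide ketone may condense sluggishly, and the aldehyde may be lost to Cannizzaro reaction. The fallback sets out from 1 and comes back at 6. It bypasses steps 1 and 2 by building the bridge at the ester oxidation level, so no oxidation is needed (Baker–Venkataraman route).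
- Compound 1 is O-acylated with bought 2,3-dimethoxybenzoyl chloride in pyridine to give 2-acetyl-3,5,6-trimethoxyphenyl 2,3-dimethoxybenzoate F2.
- KOH in pyridine at 50 °C moves the aroyl group from oxygen to the acetyl carbon, giving 1-(2,3-dimethoxyphenyl)-3-(2-hydroxy-3,4,6-trimethoxyphenyl)propane-1,3-dione F3.
- Catalytic H2SO4 in AcOH at 100 °C cyclodehydrates F3 to 6.

**Further compounds**
F1 | step 3 | 2',3',5,7,8-pentahydroxyflavone | Oc1cccc(-c2cc(=O)c3c(O)cc(O)c(O)c3o2)c1O
F0 | step 2 | none | none
F2 | step 1 | 2-acetyl-3,5,6-trimethoxyphenyl 2,3-dimethoxybenzoate | COc1cccc(C(=O)Oc2c(C(C)=O)c(OC)cc(OC)c2OC)c1OC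
F3 | step 1 | 1-(2,3-dimethoxyphenyl)-3-(2-hydroxy-3,4,6-trimethoxyphenyl)propane-1,3-dione | COc1cccc(C(=O)CC(=O)c2c(O)c(OC)c(OC)cc2OC)c1OC
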